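The benzene ring is built, not bought: its two meta oxygens (phenolic O on C3′, methoxy O on C5′) flanking the chain-bearing C1′ are the carbonyls of a symmetric 5-alkylcyclohexane-1,3-dione. A Michael–Claisen annulation of dimethyl malonate onto an acyclic δ-alkoxy methyl enone forges ring bonds C1′–C2′ and C3′–C4′ in one operation and closes the six-membered carbocycle; decarboxylation, O-methylation and dehydrogenation then give the monomethyl resorcinol without any regiochemical choice. The enone precursor already holds both stereocentres, C8 (from a resolved epoxide) as a benzyl ether and C2 (from an asymmetric allylation) as a PMB ether, so the ring-forming step needs only chemoselectivity.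

Key step: step 8

Remark (conventions): chain locants are those of the target (C1 benzylic CH2, C2 acetoxy carbon, C8 carbinol carbon) unless a compound number is given; ring locants carry primes (C1′ bears the chain). salen = N,N′-bis(3,5-di-tert-butylsalicylidene)cyclohexane-1,2-diamine dianion; Ipc = isopinocampheyl of the (+)-α-pinene series.

Step 1
Reactants: 1 racemic 2-pentyloxirane (1,2-epoxyheptane)
Product: 2 (2S)-2-pentyloxirane
Conditions: (S,S)-(salen)Co(OAc) (0.5 mol%), H2O (0.55 equiv), neat, 0 °C → rt; distillation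
Reagents that add atoms: none
Why: Jacobsen hydrolytic kinetic resolution, in which the (S,S)-configured trivalent-cobalt salen catalyst is chosen as the antipode that hydrates the (R)-epoxide much faster than the (S)-epoxide, so that the volatile (S)-enantiomer carrying the future C8 configuration should be recovered in high enantiomeric purity by distillation from the diol.

Step 2
Reactants: 2 (2S)-2-pentyloxirane; 3 6-bromohex-1-ene
Product: 5 (6S)-tridec-12-en-6-ol, via hex-5-enylmagnesium bromide 4 (not isolated)
Conditions: 3, Mg, THF, rt → 40 °C; then CuI (10 mol%), 2, THF, −30 → 0 °C; aq. NH4Cl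
Reagents that add atoms: none
Why: Copper-catalysed Grignard opening of a terminal epoxide is an SN2 attack at the unsubstituted carbon, so the stereogenic C–O carbon is not touched and becomes C8 with the (S) configuration, while the terminal alkene is carried as a latent aldehyde.

Step 3
Reactants: 5 (6S)-tridec-12-en-6-ol
Product: 6 benzyl (6S)-tridec-12-en-6-yl ether
Conditions: NaH, BnBr, Bu4NI (cat.), THF/DMF, 0 °C → rt
Reagents that add atoms: benzyl bromide, BrCc1ccccc1
Why: Williamson etherification of the secondary sodium alkoxide with benzyl bromide gives an ether that is inert to ozone at low temperature, boranes, base, mild acid and DDQ and is cleaved only in the final hydrogenolysis.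

Step 4
Reactants: 6 benzyl (6S)-tridec-12-en-6-yl ether
Product: 8 (7S)-7-(benzyloxy)dodecanal, via ozonide 7 (not isolated)
Conditions: O3, CH2Cl2, −78 °C, stopped at first blue colour, N2 purge; then PPh3, −78 °C → rt
Reagents that add atoms: ozone, [O-][O+]=O
Why: Ozonolysis with reductive (PPh3) work-up cleaves the only C=C bond to the aldehyde, the terminal alkene reacting far faster than the benzylic C–H bonds of the ether when the gas flow is stopped at the first blue tinge.

Step 5
Reactants: 8 (7S)-7-(benzyloxy)dodecanal; 9 allylmagnesium bromide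
Product: 12 (4R,10S)-10-(benzyloxy)pentadec-1-en-4-ol, via (−)-B-allyldiisopinocampheylborane 10 (not isolated), via borinate ester 11 (not isolated)
Conditions: (−)-Ipc2BOMe, 9, Et2O, 0 °C → rt; then 8, −78 °C; then 3 M NaOH, 30% H2O2, 0 °C → rt
Reagents that add atoms: none
Why: Brown asymmetric allylboration through a closed chair (Zimmerman–Traxler) transition state, in which the (+)-α-pinene-derived isopinocampheyl groups deliver the allyl group to the Si face of the unbranched aldehyde, sets the new carbinol carbon (future C2) as (R) under reagent control, the remote C10 ether exerting no influence.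

Step 6
Reactants: 12 (4R,10S)-10-(benzyloxy)pentadec-1-en-4-ol
Product: 13 1-({[(4R,10S)-10-(benzyloxy)pentadec-1-en-4-yl]oxy}methyl)-4-methoxybenzene (PMB ether of 12)
Conditions: NaH, 4-methoxybenzyl chloride, Bu4NI (cat.), DMF, 0 °C → rt
Reagents that add atoms: 4-methoxybenzyl chloride, COc1ccc(CCl)cc1
Why: Williamson etherification with 4-methoxybenzyl chloride turns the C2 oxygen into an ether, a poor leaving group for the base-mediated annulation that can later be removed oxidatively in the presence of benzyl ethers.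

Step 7
Reactants: 13 PMB ether of 12; 14 but-3-en-2-one (methyl vinyl ketone)
Product: 15 (3E,6R,12S)-12-(benzyloxy)-6-[(4-methoxybenzyl)oxy]heptadec-3-en-2-one
Conditions: second-generation Grubbs catalyst (3 mol%), 14 (4 equiv), CH2Cl2, 40 °C
Reagents that add atoms: none
Why: Olefin cross-metathesis between an unhindered terminal alkene and the electron-poor, slowly homodimerising methyl vinyl ketone should favour the hetero-coupled (E)-enone, driven by loss of ethene, and the ruthenium carbene tolerates both ethers.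

Step 8
Reactants: 15 (3E,6R,12S)-12-(benzyloxy)-6-[(4-methoxybenzyl)oxy]heptadec-3-en-2-one; 16 dimethyl malonate
Product: 18 methyl 6-[(2R,8S)-8-(benzyloxy)-2-[(4-methoxybenzyl)oxy]tridecyl]-2,4-dioxocyclohexane-1-carboxylate (ring centres as a mixture), via acyclic Michael adduct 17 (not isolated)
Conditions: 16 (1.3 equiv), NaOMe (1.3 equiv), MeOH, 0 °C; 15 added dropwise, rt, then reflux; 1 M HCl to pH 3–4 at 0 °C
Reagents that add atoms: none
Why: Preformed sodiomalonate adds 1,4 to C4 of enone 15, proton transfer moves the charge to the methyl-ketone carbon C1, and that enolate acylates one malonate ester with loss of methoxide, so both ring bonds (arene C1′–C2′ and C3′–C4′) are made in one flask and the sequence is pulled forward by the doubly stabilised β-diketone enolate. The closest known reaction type is the Michael–Claisen (Dieckmann-type) annulation of malonates with α,β-unsaturated methyl ketones, the classical entry to dimedone and to 5-alkyl-dihydroresorcinols. The carbocycle closes in a 6-(enolexo)-exo-trig mode. The two ring CH centres form as a mixture that is erased by decarboxylation and aromatisation, no lasting stereocentre is created, and the two chain stereocentres are not touched. The only selectivity needed is chemoselectivity, conjugate addition ahead of γ-deprotonation at C5 of 15 and E1cB loss of the C6 oxygen; it is secured by the ether (alkoxide, not carboxylate) leaving group at C6, by slow addition of 15 to an excess of the soft, weakly basic malonate anion so that little free methoxide meets the enone, and by the fact that Michael adduct 17 has no elimination pathway left.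

Step 9
Reactants: 18 methyl 6-[(2R,8S)-8-(benzyloxy)-2-[(4-methoxybenzyl)oxy]tridecyl]-2,4-dioxocyclohexane-1-carboxylate
Product: 20 5-[(2R,8S)-8-(benzyloxy)-2-[(4-methoxybenzyl)oxy]tridecyl]cyclohexane-1,3-dione, via β-keto acid 19 (not isolated)
Conditions: 2 M aq. NaOH, MeOH, 65 °C; then 2 M HCl to pH 3, 50 °C
Reagents that add atoms: none
Why: Saponification of the methyl ester followed by acidification gives a β-keto acid that decarboxylates through the usual six-membered cyclic transition state on gentle warming, leaving the symmetric 5-substituted 1,3-dione, while the benzyl and PMB ethers tolerate hot aqueous base and brief exposure to dilute acid.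

Step 10
Reactants: 20 5-[(2R,8S)-8-(benzyloxy)-2-[(4-methoxybenzyl)oxy]tridecyl]cyclohexane-1,3-dione
Product: 21 5-[(2R,8S)-8-(benzyloxy)-2-[(4-methoxybenzyl)oxy]tridecyl]-3-methoxycyclohex-2-en-1-one (ring C5 epimers)
Conditions: MeOH, HC(OMe)3 (3 equiv), TsOH·H2O (5 mol%), rt
Reagents that add atoms: methanol, CO
Why: Acid-catalysed enol etherification of a cyclic 1,3-dione (a vinylogous Fischer esterification driven by orthoformate scavenging of water) needs no regiocontrol because the dione is symmetric about ring C5, and the new ring stereocentre is a transient mixture.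

Step 11
Reactants: 21 5-[(2R,8S)-8-(benzyloxy)-2-[(4-methoxybenzyl)oxy]tridecyl]-3-methoxycyclohex-2-en-1-one
Product: 24 3-[(2R,8S)-8-(benzyloxy)-2-[(4-methoxybenzyl)oxy]tridecyl]-5-methoxyphenol, via silyl dienol ether 22 (not isolated), via dienone tautomer 23 (not isolated)
Conditions: LiN(iPr)2 (1.2 equiv), THF, −78 °C; TMSCl, −78 → 0 °C; solvent exchange; then Pd(OAc)2 (1.05 equiv), MeCN, rt
Reagents that add atoms: none
Why: Kinetic α′-deprotonation of the vinylogous ester at ring C6 followed by O-silylation gives the cross-conjugated silyl dienol ether, and its Saegusa–Ito oxidation by divalent palladium (β-hydride elimination from ring C5) gives a dienone that tautomerises irreversibly to the 3-methoxyphenol, erasing the ring stereocentre and leaving the chain ethers untouched.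

Step 12
Reactants: 24 3-[(2R,8S)-8-(benzyloxy)-2-[(4-methoxybenzyl)oxy]tridecyl]-5-methoxyphenol
Product: 25 1-(benzyloxy)-3-[(2R,8S)-8-(benzyloxy)-2-[(4-methoxybenzyl)oxy]tridecyl]-5-methoxybenzene
Conditions: BnBr (1.2 equiv), K2CO3 (2 equiv), acetone, 55 °C
Reagents that add atoms: benzyl bromide, BrCc1ccccc1
Why: Williamson O-alkylation of the potassium phenoxide with benzyl bromide shields the electron-rich phenol from the quinone oxidant of the next step with a group that will leave together with the C8 benzyl ether.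

Step 13
Reactants: 25 1-(benzyloxy)-3-[(2R,8S)-8-(benzyloxy)-2-[(4-methoxybenzyl)oxy]tridecyl]-5-methoxybenzene
Product: 26 (2R,8S)-8-(benzyloxy)-1-[3-(benzyloxy)-5-methoxyphenyl]tridecan-2-ol
Conditions: DDQ (1.3 equiv), CH2Cl2/pH 7 buffer (10:1), 0 °C → rt
Reagents that add atoms: none
Why: Oxidative PMB cleavage by DDQ proceeds through hydride abstraction from the para-methoxy-stabilised benzylic carbon and hydrolysis of the resulting oxocarbenium ion, whereas the plain benzyl ethers and the meta-dioxygenated benzylic C1 lack that stabilisation and should survive.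

Step 14
Reactants: 26 (2R,8S)-8-(benzyloxy)-1-[3-(benzyloxy)-5-methoxyphenyl]tridecan-2-ol
Product: 27 (2R,8S)-8-(benzyloxy)-1-[3-(benzyloxy)-5-methoxyphenyl]tridecan-2-yl acetate
Conditions: Ac2O, pyridine, DMAP (cat.), CH2Cl2, rt
Reagents that add atoms: acetic anhydride, CC(=O)OC(C)=O
Why: DMAP-catalysed acetylation with acetic anhydride (nucleophilic acyl-transfer catalysis) esterifies the only free hydroxyl group without breaking the C2–O bond, so the (R) configuration is retained.

Step 15
Reactants: 27 (2R,8S)-8-(benzyloxy)-1-[3-(benzyloxy)-5-methoxyphenyl]tridecan-2-yl acetate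
Product: 28 (2R,8S)-8-hydroxy-1-(3-hydroxy-5-methoxyphenyl)tridecan-2-yl acetate
Conditions: H2 (1 atm), 10% Pd/C, EtOAc, rt
Reagents that add atoms: none
Why: Catalytic hydrogenolysis over Pd/C cleaves the two benzylic C–O bonds (aryl benzyl ether and C8 benzyl ether) to toluene, whereas the C2 acetate, whose C–O bond is homobenzylic, and the aryl methyl ether are inert in neutral ethyl acetate.

Compound list
1 | 2-pentyloxirane (racemic 1,2-epoxyheptane) | CCCCCC1CO1 | starting material
2 | (2S)-2-pentyloxirane | CCCCC[C@H]1CO1 | intermediate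
3 | 6-bromohex-1-ene | C=CCCCCBr | starting material
4 | hex-5-en-1-ylmagnesium bromide | C=CCCCC[Mg]Br | intermediate
5 | (6S)-tridec-12-en-6-ol | CCCCC[C@H](O)CCCCCC=C | intermediate
6 | benzyl (6S)-tridec-12-en-6-yl ether | CCCCC[C@H](OCc1ccccc1)CCCCCC=C | intermediate
7 | 3-[(6S)-6-(benzyloxy)undecyl]-1,2,4-trioxolane (ozonide, ring carbon unspecified) | CCCCC[C@H](OCc1ccccc1)CCCCCC1OCOO1 | intermediate
8 | (7S)-7-(benzyloxy)dodecanal | CCCCC[C@H](OCc1ccccc1)CCCCCC=O | intermediate
9 | allylmagnesium bromide | C=CC[Mg]Br | starting material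
10 | (−)-B-allyldiisopinocampheylborane (both Ipc groups from (+)-α-pinene) | C=CCB([C@@H]1C[C@@H]2C[C@@H](C2(C)C)[C@H]1C)[C@@H]1C[C@@H]2C[C@@H](C2(C)C)[C@H]1C | intermediate
11 | (4R,10S)-10-(benzyloxy)pentadec-1-en-4-yl diisopinocampheylborinate | CCCCC[C@H](OCc1ccccc1)CCCCC[C@H](CC=C)OB([C@@H]1C[C@@H]2C[C@@H](C2(C)C)[C@H]1C)[C@@H]1C[C@@H]2C[C@@H](C2(C)C)[C@H]1C | intermediate
12 | (4R,10S)-10-(benzyloxy)pentadec-1-en-4-ol | CCCCC[C@H](OCc1ccccc1)CCCCC[C@H](CC=C)O | intermediate
13 | 1-({[(4R,10S)-10-(benzyloxy)pentadec-1-en-4-yl]oxy}methyl)-4-methoxybenzene | CCCCC[C@H](OCc1ccccc1)CCCCC[C@H](CC=C)OCc1ccc(OC)cc1 | intermediate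
14 | but-3-en-2-one (methyl vinyl ketone) | CC(=O)C=C | starting material
15 | (3E,6R,12S)-12-(benzyloxy)-6-[(4-methoxybenzyl)oxy]heptadec-3-en-2-one | CCCCC[C@H](OCc1ccccc1)CCCCC[C@H](C/C=C/C(C)=O)OCc1ccc(OC)cc1 | intermediate
16 | dimethyl malonate | COC(=O)CC(=O)OC | starting material
17 | dimethyl 2-[(6R,12S)-12-(benzyloxy)-6-[(4-methoxybenzyl)oxy]-2-oxoheptadecan-4-yl]propanedioate (C4 epimers) | CCCCC[C@H](OCc1ccccc1)CCCCC[C@H](CC(CC(C)=O)C(C(=O)OC)C(=O)OC)OCc1ccc(OC)cc1 | intermediate
18 | methyl 6-[(2R,8S)-8-(benzyloxy)-2-[(4-methoxybenzyl)oxy]tridecyl]-2,4-dioxocyclohexane-1-carboxylate (ring centres as a mixture) | CCCCC[C@H](OCc1ccccc1)CCCCC[C@H](CC1CC(=O)CC(=O)C1C(=O)OC)OCc1ccc(OC)cc1 | intermediate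
19 | 6-[(2R,8S)-8-(benzyloxy)-2-[(4-methoxybenzyl)oxy]tridecyl]-2,4-dioxocyclohexane-1-carboxylic acid (ring centres as a mixture) | CCCCC[C@H](OCc1ccccc1)CCCCC[C@H](CC1CC(=O)CC(=O)C1C(=O)O)OCc1ccc(OC)cc1 | intermediate
20 | 5-[(2R,8S)-8-(benzyloxy)-2-[(4-methoxybenzyl)oxy]tridecyl]cyclohexane-1,3-dione | CCCCC[C@H](OCc1ccccc1)CCCCC[C@H](CC1CC(=O)CC(=O)C1)OCc1ccc(OC)cc1 | intermediate
21 | 5-[(2R,8S)-8-(benzyloxy)-2-[(4-methoxybenzyl)oxy]tridecyl]-3-methoxycyclohex-2-en-1-one (ring C5 epimers) | CCCCC[C@H](OCc1ccccc1)CCCCC[C@H](CC1CC(=O)C=C(OC)C1)OCc1ccc(OC)cc1 | intermediate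
22 | 1-(trimethylsilyloxy)-5-methoxy-3-[(2R,8S)-8-(benzyloxy)-2-[(4-methoxybenzyl)oxy]tridecyl]cyclohexa-1,5-diene (ring C3 epimers) | CCCCC[C@H](OCc1ccccc1)CCCCC[C@H](CC1C=C(O[Si](C)(C)C)C=C(OC)C1)OCc1ccc(OC)cc1 | intermediate
23 | 5-[(2R,8S)-8-(benzyloxy)-2-[(4-methoxybenzyl)oxy]tridecyl]-3-methoxycyclohexa-2,5-dien-1-one | CCCCC[C@H](OCc1ccccc1)CCCCC[C@H](CC1=CC(=O)C=C(OC)C1)OCc1ccc(OC)cc1 | intermediate
24 | 3-[(2R,8S)-8-(benzyloxy)-2-[(4-methoxybenzyl)oxy]tridecyl]-5-methoxyphenol | CCCCC[C@H](OCc1ccccc1)CCCCC[C@H](Cc1cc(O)cc(OC)c1)OCc1ccc(OC)cc1 | intermediate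
25 | 1-(benzyloxy)-3-[(2R,8S)-8-(benzyloxy)-2-[(4-methoxybenzyl)oxy]tridecyl]-5-methoxybenzene | CCCCC[C@H](OCc1ccccc1)CCCCC[C@H](Cc1cc(OCc2ccccc2)cc(OC)c1)OCc1ccc(OC)cc1 | intermediate
26 | (2R,8S)-8-(benzyloxy)-1-[3-(benzyloxy)-5-methoxyphenyl]tridecan-2-ol | CCCCC[C@H](OCc1ccccc1)CCCCC[C@H](Cc1cc(OCc2ccccc2)cc(OC)c1)O | intermediate
27 | (2R,8S)-8-(benzyloxy)-1-[3-(benzyloxy)-5-methoxyphenyl]tridecan-2-yl acetate | CCCCC[C@H](OCc1ccccc1)CCCCC[C@H](Cc1cc(OCc2ccccc2)cc(OC)c1)OC(C)=O | intermediate
28 | (2R,8S)-8-hydroxy-1-(3-hydroxy-5-methoxyphenyl)tridecan-2-yl acetate | CCCCC[C@H](O)CCCCC[C@H](Cc1cc(O)cc(OC)c1)OC(C)=O | target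

Total step count: 15. Longest linear sequence: 15 steps (1 → 28).

Steps most likely to fail

Step 8. The enone may be deprotonated at its γ-carbon and expel the PMB-oxide by vinylogous E1cB elimination faster than it accepts the malonate, which would destroy the C2 stereocentre. The fallback keeps the same ring but changes acceptor and nucleophile. Setting out from alkene 13, cross-metathesis with methyl acrylate (second-generation Grubbs catalyst, CH2Cl2, 40 °C) should give methyl (2E,5R,11S)-11-(benzyloxy)-5-[(4-methoxybenzyl)oxy]hexadec-2-enoate F1, whose γ-hydrogens are far less acidic than those of the ketone. Methyl acetoacetate and NaOMe in refluxing MeOH would then add to it to give dimethyl 2-acetyl-3-{(2R,8S)-8-(benzyloxy)-2-[(4-methoxybenzyl)oxy]tridecyl}pentanedioate F2. This adduct closes by Claisen attack of its acetyl methyl group on the chain ester to the same keto ester 18, where the route is rejoined.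

Step 11. Hydrolysis of the moisture-sensitive silyl dienol ether back to 21, or stalling of the oxidation as palladium black separates, may leave the ring unaromatised. The fallback uses selenium instead of palladium and isolates an intermediate. Setting out from 21, LiN(iPr)2 then PhSeCl (THF, −78 °C) gives 5-[(2R,8S)-8-(benzyloxy)-2-[(4-methoxybenzyl)oxy]tridecyl]-3-methoxy-6-(phenylselanyl)cyclohex-2-en-1-one F3. H2O2 and pyridine in CH2Cl2 at 0 °C oxidise it to the selenoxide, 6-(benzeneseleninyl)-5-[(2R,8S)-8-(benzyloxy)-2-[(4-methoxybenzyl)oxy]tridecyl]-3-methoxycyclohex-2-en-1-one F4. Its syn-elimination toward ring C5 gives dienone 23 and, by tautomerisation, phenol 24, where the route is rejoined.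

Step 5. Incomplete facial discrimination in the allylboration would leave a C2 epimer that cannot be removed, because the 1,7-related stereocentres make the diastereomers chromatographically alike. The fallback replaces reagent-controlled addition by a second kinetic resolution. Setting out from alkene 6, epoxidation with mCPBA (CH2Cl2, 0 °C) gives 2-[(6S)-6-(benzyloxy)undecyl]oxirane F5 as both epoxide epimers. Hydrolytic kinetic resolution with (R,R)-(salen)Co(OAc) and water (0.55 equiv) removes the (2S)-epimer as its diol and leaves (2R)-2-[(6S)-6-(benzyloxy)undecyl]oxirane F6. Opening at the terminal carbon with vinylmagnesium bromide and catalytic CuI (THF, −30 °C) gives homoallylic alcohol 12, where the route is rejoined.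

Further compounds
F1 | step 8 | methyl (2E,5R,11S)-11-(benzyloxy)-5-[(4-methoxybenzyl)oxy]hexadec-2-enoate | CCCCC[C@H](OCc1ccccc1)CCCCC[C@H](C/C=C/C(=O)OC)OCc1ccc(OC)cc1
F2 | step 8 | dimethyl 2-acetyl-3-{(2R,8S)-8-(benzyloxy)-2-[(4-methoxybenzyl)oxy]tridecyl}pentanedioate (C2 and C3 epimers) | CCCCC[C@H](OCc1ccccc1)CCCCC[C@H](CC(CC(=O)OC)C(C(C)=O)C(=O)OC)OCc1ccc(OC)cc1
F3 | step 11 | 5-[(2R,8S)-8-(benzyloxy)-2-[(4-methoxybenzyl)oxy]tridecyl]-3-methoxy-6-(phenylselanyl)cyclohex-2-en-1-one | CCCCC[C@H](OCc1ccccc1)CCCCC[C@H](CC1CC(OC)=CC(=O)C1[Se]c1ccccc1)OCc1ccc(OC)cc1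
F4 | step 11 | 6-(benzeneseleninyl)-5-[(2R,8S)-8-(benzyloxy)-2-[(4-methoxybenzyl)oxy]tridecyl]-3-methoxycyclohex-2-en-1-one | CCCCC[C@H](OCc1ccccc1)CCCCC[C@H](CC1CC(OC)=CC(=O)C1[Se](=O)c1ccccc1)OCc1ccc(OC)cc1
F5 | step 5 | 2-[(6S)-6-(benzyloxy)undecyl]oxirane (both epoxide epimers) | CCCCC[C@H](OCc1ccccc1)CCCCCC1CO1
F6 | step 5 | (2R)-2-[(6S)-6-(benzyloxy)undecyl]oxirane | CCCCC[C@H](OCc1ccccc1)CCCCC[C@@H]1CO1
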